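**Plan**
Cuts: first the acyl C1–O bond to the OCH2 group of the tyrosol part, then C7–C8 of the hexacosanoyl chain. No other bond of the target has to be made.
Forward: eicosanoic acid 1 (C20) and methyl hydrogen suberate 2 (C8) are joined in one anodic event. Both free CO2H groups leave as CO2, and radicals 3 (C19) and 4 (C7) combine to the full C26 chain, methyl hexacosanoate 5.
Enabling feature: C7 and C8 lie inside the unbranched methylene run C2–C25, with C7 five CH2 groups from the C1 carbonyl. Both cut ends are therefore primary, unstabilised radicals with no α-heteroatom or branch, the class that couples at platinum and is not oxidised further.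
The one anodically fragile part, the 4-hydroxyphenyl ring, hangs on the ester oxygen and can stay outside the cell. A lipase then moves the acyl group of 5 onto the primary OH of tyrosol 6, leaves the phenol OH free and gives target 7 without protecting groups.
No ring is formed (the benzene ring comes with 6). The target has no stereocentre and no C=C bond, so no stereochemistry has to be set.

Key step: step 1

Assumption: 1, 2 and 6 are taken as catalogue chemicals (arachidic acid, suberic acid monomethyl ester, tyrosol).

Step 1
Reactants: 1 eicosanoic acid (arachidic acid); 2 methyl hydrogen suberate (8-methoxy-8-oxooctanoic acid)
Product: 5 methyl hexacosanoate, via nonadecyl radical 3 (not isolated), via 7-methoxy-7-oxoheptyl radical 4 (not isolated)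
Conditions: Pt anode/Pt cathode, undivided cell, constant current ca. 0.2 A cm−2; 2 (3 equiv), NaOMe (5 mol % of total CO2H), MeOH–hexane, 50 °C, polarity reversed at intervals, stopped when the solution turns just alkaline
Reagents that add atoms: none
Why: Crossed Kolbe electrolysis: above the critical anode potential the two carboxylates adsorbed on smooth platinum each lose one electron and CO2, and the primary radicals 3 and 4 born side by side at the electrode combine to form C7–C8, while protons are reduced to hydrogen at the cathode. The closest known reaction type is the anodic chain extension of C16–C22 fatty acids with the methyl half esters of adipic, suberic or sebacic acid. No ring is closed and no stereocentre is created. Two selectivities are needed, cross- over homo-coupling and radical coupling over a second electron transfer to the cation (Hofer–Moest path). The first is statistical, since 3 and 4 are alike in reactivity, and is steered by the excess of the cheap half ester 2 so that most of 3 meets 4, the two symmetrical dimers differing from 5 by one ester group more or less and so being removable on silica or by crystallisation. The second is secured by the substrate, both radical carbons being primary, unbranched and free of α-heteroatoms, and by weakly acidic methanol, high current density and platinum; the methyl ester keeps the second carboxyl of the C8 diacid silent and methanol as solvent makes ester exchange degenerate.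

Step 2
Reactants: 5 methyl hexacosanoate; 6 tyrosol (4-(2-hydroxyethyl)phenol)
Product: 7 2-(4-hydroxyphenyl)ethyl hexacosanoate (target)
Conditions: 6 (2 equiv), immobilised Candida antarctica lipase B, 4 Å MS, 2-methyl-2-butanol–toluene, 70 °C
Reagents that add atoms: none
Why: Lipase-catalysed transesterification, a reaction type well known for tyrosol with methyl, ethyl or vinyl esters of fatty acids: the enzyme accepts long unbranched acyl chains and primary alcohols but neither phenols nor the tertiary alcohol solvent as acyl acceptors, so only the CH2OH of 6 should be acylated, and trapping of methanol on the sieves pulls the equilibrium to 7.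

**Compound list**
1 | eicosanoic acid (arachidic acid) | CCCCCCCCCCCCCCCCCCCC(=O)O | starting material
2 | methyl hydrogen suberate (8-methoxy-8-oxooctanoic acid) | COC(=O)CCCCCCC(=O)O | starting material
3 | nonadecyl radical | CCCCCCCCCCCCCCCCCC[CH2] | intermediate
4 | 7-methoxy-7-oxoheptyl radical | [CH2]CCCCCC(=O)OC | intermediate
5 | methyl hexacosanoate | CCCCCCCCCCCCCCCCCCCCCCCCCC(=O)OC | intermediate
6 | tyrosol, 4-(2-hydroxyethyl)phenol | OCCc1ccc(O)cc1 | starting material
7 | 2-(4-hydroxyphenyl)ethyl hexacosanoate | CCCCCCCCCCCCCCCCCCCCCCCCCC(=O)OCCc1ccc(O)cc1 | target

Total step count: 2. Longest linear sequence: 2.

**Steps most likely to fail** (the route has only two steps, so both are ranked)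

Step 1.
- What may go wrong: material is lost to coupling of each radical with its own kind. Waxy deposit fouls the anode, so the potential falls below the Kolbe regime. The radicals are oxidised further to cations that are trapped by the solvent or eliminate.
- Fallback: the C7–C8 bond is made as a C=C bond by olefin cross-metathesis and saturated afterwards. It sets out from tyrosol 6. Lipase-catalysed esterification of its primary OH with oct-7-enoic acid (C=CCCCCCC(=O)O; immobilised Candida antarctica lipase B, 4 Å MS, 2-methyl-2-butanol, 50 °C) should give 2-(4-hydroxyphenyl)ethyl oct-7-enoate F1.
- Cross-metathesis of F1 with an excess of icos-1-ene (C=CCCCCCCCCCCCCCCCCCC) follows, using Hoveyda–Grubbs second-generation catalyst in CH2Cl2 at 40 °C, with 1,4-benzoquinone against double-bond migration. It should give 2-(4-hydroxyphenyl)ethyl (E)-hexacos-7-enoate F2 together with its Z isomer, which is of no consequence.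
- Hydrogenation (H2, Pd/C, EtOAc–THF) removes the double bond, and the fallback comes back to the route at target 7.

Step 2.
- What may go wrong: acyl transfer is slow or incomplete because the C26 ester dissolves poorly and fits the enzyme less well than shorter chains. Methanol release is reversible. The enzyme loses activity at the temperature needed for dissolution.
- Fallback: enzymatic acyl transfer is replaced by activation of the alcohol. It sets out from 5. Saponification (KOH, EtOH–THF–H2O, reflux, then HCl) should give hexacosanoic acid F3.
- A Mitsunobu esterification of F3 with 6 (PPh3, DIAD, THF, 0 to 40 °C) follows. Only the aliphatic OH is turned into an oxyphosphonium leaving group, and the carboxylate, far more acidic than the phenol, is the nucleophile. This comes back to the route at target 7.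

**Further compounds**
F1 | step 1 | 2-(4-hydroxyphenyl)ethyl oct-7-enoate | C=CCCCCCC(=O)OCCc1ccc(O)cc1
F2 | step 1 | 2-(4-hydroxyphenyl)ethyl (E)-hexacos-7-enoate | CCCCCCCCCCCCCCCCCC/C=C/CCCCCC(=O)OCCc1ccc(O)cc1
F3 | step 2 | hexacosanoic acid | CCCCCCCCCCCCCCCCCCCCCCCCCC(=O)O
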